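(The constants used here come from no measurement, and the outcome is calculated.)

Temperature is what separates alpha from epsilon: the charges are the same, but one flask stands at 5 °C and the other at −15 °C.

| flask | free monomer | transfer agent | protic impurity | initiator | time | remark | temperature |
|---|---|---|---|---|---|---|---|
| zeta | 0.58 M | 0.174 M | 0.174 M | 2.9 mM | 2.5 h | at −15 °C until 30 min, from then on at 25 °C |  |
| alpha | 0.58 M | 0.174 M | 0.174 M | 2.9 mM | 2.5 h |  | 5 °C |
| epsilon | 0.58 M | 0.174 M | 0.174 M | 2.9 mM | 2.5 h |  | −15 °C |
| eta | 0.58 M | 0.174 M | 0.174 M | 2.9 mM | 2.5 h |  | 25 °C |

    free monomer + initiator → living end + monomer in chains (k1 = 0.0365 M⁻¹ s⁻¹, Ea1 = 45.0 kJ mol⁻¹)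
    living end + transfer agent → dead chain (k2 = 0.00278 M⁻¹ s⁻¹, Ea2 = 53.0 kJ mol⁻¹)
    2 initiator ⇌ resting dimer, settled at all times (K3 = 220 M⁻¹, ΔH3 = 9.00 kJ mol⁻¹)
    free monomer + living end → monomer in chains + living end, rate k4*[living end]*[free monomer] (k4 = 0.799 M⁻¹ s⁻¹, Ea4 = 46.0 kJ mol⁻¹)
    protic impurity + free monomer → quenched substrate (k5 = 0.00558 M⁻¹ s⁻¹, Ea5 = 71.0 kJ mol⁻¹)
    (constants at 25 °C)

- a step written with two of one species runs at k times the square of its concentration and takes two of it each time
- the constants hold at 25 °C; other temperatures follow from the activation energies and enthalpies

* the flask with the highest amount of monomer in chains, in percent of the free monomer charged ("all alike" if they lie within 1.5 percentage points) (zeta / alpha / epsilon / eta / all alike)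
* final monomer in chains, as a percentage of the free monomer charged, in zeta
* final monomer in chains, as a percentage of the free monomer charged, in alpha
* final monomer in chains, as a percentage of the free monomer charged, in epsilon
* final monomer in chains, as a percentage of the free monomer charged, in eta

The step with initiator takes one free monomer per initiator, 0.500% of the monomer charge if the whole initiator charge goes that way. Beyond that, free monomer has two ways to go, so reckon each as a pseudo-first-order loss. Freeze the living ends at the initiator charge and the protic impurity at its own charge, with the constants taken at the flask's temperature. Then a is the growth constant times the initiator charge, b is the quench constant times the impurity charge, and τ = 1/(a + b) is the life of free monomer.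

epsilon: a = 0.470 h⁻¹, b = 0.0413 h⁻¹, a/(a + b) = 91.9%, τ = 1.95 h

alpha: a = 2.20 h⁻¹, b = 0.446 h⁻¹, a/(a + b) = 83.1%, τ = 0.378 h

eta: a = 8.34 h⁻¹, b = 3.50 h⁻¹, a/(a + b) = 70.5%, τ = 0.0845 h

The fraction a/(a + b) is the chain share, the part of the consumed monomer that enters chains while ends and impurity stand frozen; it is a selectivity. The frozen ends are fair because transfer needs 15.8 h to kill an end in epsilon, longer than that flask's τ, and 2.67 h in alpha, again longer than its τ.

The quench step's activation energy exceeds the growth step's by 25.0 kJ mol⁻¹, so epsilon has the higher share. But epsilon's τ is 1.95 h against the 2.5 h of the run, while alpha's is shorter. Multiply the share by the part consumed, one minus exp(−t/τ), where t is the time of the run: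

epsilon 66.4%, alpha 83.0%, eta 70.5%

So in my reckoning alpha ends higher than epsilon because its part consumed is larger, 99.9% against 72.3%, and alpha stands highest of the three. Two figures are rough. In eta the reckoned quench would take 98.4% of the impurity charge, so the frozen impurity fails there and I expect eta above my number. In epsilon the initiator's own life against free monomer at its charge is 13.1 min, a delay the clock ignores, so I expect epsilon below mine. I reckon zeta on epsilon's figures for 30 min, which by this clock consumes 22.6% of the monomer, and on eta's afterwards, which gives 75.3%.

The forecast says alpha, with 84% there, 59% in epsilon, 76% in eta and 79.5% in zeta, on the grounds that at its best flask “conversion is almost complete and quenching is still modest”. It agrees with my choice of flask. It stands higher than mine for eta and zeta, and lower for epsilon.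

The simulation gives 82.5% in alpha, 78.0% in zeta, 76.0% in eta and 59.4% in epsilon, so alpha is highest.

Left until 25.0 h, epsilon reaches 91.0% beside its chain share of 91.9%, and alpha reaches 83.6% beside 83.1%. A further flask is epsilon with 0.012 M of initiator. For it a = 1.95 h⁻¹ while b stays, so the chain share is 97.9% and τ is 0.503 h, and the product with the part consumed is 97.2%. At 2.50 h that flask holds 3.33% quenched substrate, 2.81% free monomer and 93.9% monomer in chains.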